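Decide between the two flasks by one comparison: at the last moment of each, set what makes D against what removes it.

| setting | gamma | delta | Thursday's | Wednesday's |
|---|---|---|---|---|
| L | 0.13 M | 0.30 M | 0.20 M | 0.20 M |
| temperature | 32 °C | 49 °C | 55 °C | 25 °C |
| remark | run made earlier | run made earlier |  |  |
| time |  |  | 8.0 d | 2.5 d |

- gamma (time / h: D / %, L / %): 3.00: 7.2, 91.9; 5.00: 10.2, 88.2; 8.00: 16.8, 81.9; 12.0: 24.5, 75.5; 20.0: 33.6, 64.9; 40.0: 47.5, 47.8
- delta (time / h: D / %, L / %): 1.00: 17.5, 82.5; 1.50: 23.5, 75.2; 2.50: 33.5, 65.1; 4.00: 41.4, 53.6; 6.00: 48.2, 43.4; 12.0: 52.9, 28.4

(standard deviation of a reading: 0.5 percentage points)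

* which one finishes higher in amount of D, in percent of the L charged ("neither" within 2 percentage points) (Thursday's / Wednesday's / neither)
* amount of D at the end, in percent of the L charged, Thursday's
* amount of D at the end, in percent of the L charged, Wednesday's

- a species is counted by the L in it: one D counts as two

Call f the fraction of the charge still L. In each run 1/f climbs nearly straight, so L goes second order, with slope 0.0273 h⁻¹ in gamma and 0.210 h⁻¹ in delta. Per unit of charge, delta runs 3.33 times as fast. D + L also falls behind the charge late in each run, so I take D to leak into something unread. Between the last two readings, the growth of that gap per unit of mean D and time gives a loss pace of 0.00395 h⁻¹ in gamma and 0.0340 h⁻¹ in delta, rough under the scatter.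

Carry both paces to each temperature by a steady factor per degree, and scale L's pace with the charge. Turn them into clocks and order them, shortest first: L on Thursday's, 4.67 h; D on Thursday's, 13.8 h; L on Wednesday's, 39.1 h; Wednesday's time, 60 h; Thursday's time, 192 h; D on Wednesday's, 615 h. So Thursday's lasts 13.9 D clocks and Wednesday's 0.0976.

Then f = 1/(1 + time/L clock). Making equals loss at the balance level, f squared times D clock over L clock, a steady state that sinks as f falls. D below it climbs; D above it sinks.

On Thursday's, I reckon f at 2.37 % and the level at 0.166 %. D follows it, since its clock is shorter than the time f takes to change. On Wednesday's, I reckon f at 39.5 % and the level at 245 %, above the whole charge, so D is still climbing. Taking the charge less L, less the leak from a D growing evenly, I expect 57.6 %.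

The forecast names Wednesday's, with 56 % on Wednesday's, slightly below my figure, and on Thursday's, “assuming first-order decay”, 0.2 %. The flasks give Wednesday's as the higher, with 56.0 % against 0.173 %.

    2 L → D (k = 0.0590 L mol⁻¹ h⁻¹, Ea = 60.0 kJ mol⁻¹)
    D → G (k = 0.00120 h⁻¹, Ea = 114 kJ mol⁻¹)
    (constants at 25 °C)

Thursday's trace comes from the reaction of D to G: struck out, Thursday's holds 97.6 % D, not 0.173 %. The balance level 0.166 % stands beside that result. Now read Wednesday's at 6.0 d: I reckon f at 21.4 % and the level at 71.7 %, while the charge less L, less the same even leak, gives D as 69.4 %, which is below the level, so D should still be climbing. The flask gives 68.2 %.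

(The runs were computed for substances that don't exist.)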